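The flavanone is cut between C3 and C4 of ring C. C4 is carried as the formyl carbon of a hexasubstituted ring A benzaldehyde and C2–C3 as a 1-arylvinyl ether on the neighbouring oxygen O1. One rhodium-catalysed intramolecular hydroacylation then joins the formyl carbon to the terminal vinyl carbon, closes the pyranone ring and sets the only stereocentre, C2, by catalyst control, without reagent, by-product or change of oxidation level. It exploits the 1,3 relation between the C4 carbonyl and the O1–C2 benzylic ether across the C3 methylene. The precursor is achiral: a MOM-protected triprenylated 2-(1-arylvinyloxy)benzaldehyde, assembled by Mitsunobu etherification and dehydrochlorination.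

Key step: step 8

Assumption: the route is written for the DTBM-SEGPHOS enantiomer that gives the (2S) product in step 8; the first run shows which one that is.

Step 1
Reactants: 1 2,4,6-trihydroxybenzaldehyde; 2 prenyl bromide (1-bromo-3-methylbut-2-ene, 2.2 equiv)
Product: 3 2,4,6-trihydroxy-3,5-bis(3-methylbut-2-en-1-yl)benzaldehyde
Conditions: 10% aq KOH, 0 °C to rt
Reagents that add atoms: none
Why: The phloroglucinol-type phenoxide is ambident and in water should react at carbon, so double C-prenylation of the phenoxide fills the two equivalent free ring positions; no stereocentre is formed.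

Step 2
Reactants: 3 2,4,6-trihydroxy-3,5-bis(3-methylbut-2-en-1-yl)benzaldehyde
Product: 4 2-hydroxy-4,6-bis(methoxymethoxy)-3,5-bis(3-methylbut-2-en-1-yl)benzaldehyde
Conditions: MOMCl (2.2 equiv), iPr2NEt, CH2Cl2, 0 °C to rt
Reagents that add atoms: chloromethyl methyl ether (MOMCl), COCCl
Why: Williamson-type O-alkylation with an amine base should protect the para hydroxyl and one of the two equivalent ortho hydroxyls and stop there, because the last ortho hydroxyl is held in a hydrogen bond to the formyl oxygen.

Step 3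
Reactants: 5 4-hydroxybenzaldehyde; 2 prenyl bromide
Product: 6 4-hydroxy-3-(3-methylbut-2-en-1-yl)benzaldehyde
Conditions: 10% aq KOH, rt
Reagents that add atoms: none
Why: Ortho C-alkylation of the phenoxide in water (C-prenylation) should place the prenyl group next to the hydroxyl, the para position being blocked by the formyl group.

Step 4
Reactants: 6 4-hydroxy-3-(3-methylbut-2-en-1-yl)benzaldehyde
Product: 7 4-(methoxymethoxy)-3-(3-methylbut-2-en-1-yl)benzaldehyde
Conditions: MOMCl, iPr2NEt, CH2Cl2, 0 °C to rt
Reagents that add atoms: chloromethyl methyl ether (MOMCl), COCCl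
Why: Williamson-type MOM ether formation masks the only acidic proton before the organolithium and Mitsunobu steps.

Step 5
Reactants: 7 4-(methoxymethoxy)-3-(3-methylbut-2-en-1-yl)benzaldehyde
Product: 8 rac-2-chloro-1-[4-(methoxymethoxy)-3-(3-methylbut-2-en-1-yl)phenyl]ethanol
Conditions: ICH2Cl, MeLi·LiBr, THF, −78 °C; then AcOH, −78 °C
Reagents that add atoms: chloroiodomethane, ClCI
Why: Chloromethyllithium, formed by iodine–lithium exchange in the presence of the aldehyde, should add to the formyl group (carbenoid 1,2-addition) and the cold acidic quench traps the chlorohydrin before epoxide closure; the new centre is racemic, which does not matter because it becomes sp2 in step 7.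

Step 6
Reactants: 4 2-hydroxy-4,6-bis(methoxymethoxy)-3,5-bis(3-methylbut-2-en-1-yl)benzaldehyde; 8 rac-2-chloro-1-[4-(methoxymethoxy)-3-(3-methylbut-2-en-1-yl)phenyl]ethanol
Product: 9 rac-2-{2-chloro-1-[4-(methoxymethoxy)-3-(3-methylbut-2-en-1-yl)phenyl]ethoxy}-4,6-bis(methoxymethoxy)-3,5-bis(3-methylbut-2-en-1-yl)benzaldehyde
Conditions: PPh3, DIAD, THF, 0 °C to rt (sonication if slow)
Reagents that add atoms: none
Why: Mitsunobu etherification should join the only free, salicylaldehyde-type acidic phenol of 4 to the activated benzylic alcohol; the configuration of the ether carbon is irrelevant at this stage.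

Step 7
Reactants: 9 rac-2-{2-chloro-1-[4-(methoxymethoxy)-3-(3-methylbut-2-en-1-yl)phenyl]ethoxy}-4,6-bis(methoxymethoxy)-3,5-bis(3-methylbut-2-en-1-yl)benzaldehyde
Product: 10 2-({1-[4-(methoxymethoxy)-3-(3-methylbut-2-en-1-yl)phenyl]ethenyl}oxy)-4,6-bis(methoxymethoxy)-3,5-bis(3-methylbut-2-en-1-yl)benzaldehyde
Conditions: KOtBu, THF, 0 °C; base-washed silica for purification
Reagents that add atoms: none
Why: E2 dehydrochlorination of a 2-chloroethyl aryl ether is the classical entry to aryl vinyl ethers, and the only β-hydrogen is the benzylic, oxygen-bearing one, so the 1-arylvinyl ether should form and the racemic centre is erased.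

Step 8
Reactants: 10 2-({1-[4-(methoxymethoxy)-3-(3-methylbut-2-en-1-yl)phenyl]ethenyl}oxy)-4,6-bis(methoxymethoxy)-3,5-bis(3-methylbut-2-en-1-yl)benzaldehyde
Product: 11 (2S)-5,7-bis(methoxymethoxy)-2-[4-(methoxymethoxy)-3-(3-methylbut-2-en-1-yl)phenyl]-6,8-bis(3-methylbut-2-en-1-yl)chroman-4-one
Conditions: [Rh(cod)Cl]2 (2.5 mol%), DTBM-SEGPHOS (5 mol%, the enantiomer that delivers the (2S) product), NaB[3,5-(CF3)2C6H3]4 (5 mol%), 1,4-dioxane, 60 °C
Reagents that add atoms: none
Why: Proposed new method: cationic monovalent rhodium should insert into the formyl C–H bond of 10 to give an acyl hydride of trivalent rhodium, the tethered 1-arylvinyl ether then inserts into Rh–H with the hydride delivered to the oxygen-bearing carbon (future C2) and rhodium bound to the terminal CH2 (future C3), and C–C reductive elimination from the seven-membered acyl alkyl rhodacycle forms the C3–C4 bond and frees the catalyst. The closest known reaction type is the enantioselective rhodium-catalysed endo hydroacylation of ortho-allylbenzaldehydes bearing a 1,1-disubstituted alkene, which gives 3-substituted tetralones; 10 is the oxygen analogue in which the benzylic CH2 is replaced by the ether oxygen, a substrate class (1-arylvinyl ethers of salicylaldehydes) on which this reaction has not been shown. Ring C is closed in a formal 6-endo-trig mode, both alkene carbons ending up in the pyranone ring. The single stereocentre C2 is created in the hydride insertion, whose enantioface selection is controlled by the chiral bisphosphine (catalyst control). The step needs endo over exo regioselectivity, which the 1,1-disubstitution secures because the exo path requires a tertiary alkyl rhodium and reductive elimination to a quaternary benzofuranone carbon, and chemoselectivity over the three prenyl groups, which are trisubstituted and cannot reach the acyl rhodium through a small ring. Decarbonylation should be held back by the fast intramolecular insertion, and the neutral conditions leave the MOM ethers and the base-labile C2 configuration untouched.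

Step 9
Reactants: 11 (2S)-5,7-bis(methoxymethoxy)-2-[4-(methoxymethoxy)-3-(3-methylbut-2-en-1-yl)phenyl]-6,8-bis(3-methylbut-2-en-1-yl)chroman-4-one
Product: 12 (2S)-5,7-dihydroxy-2-[4-hydroxy-3-(3-methylbut-2-en-1-yl)phenyl]-6,8-bis(3-methylbut-2-en-1-yl)chroman-4-one
Conditions: 3 M aq HCl, MeOH, 40–45 °C, stopped as soon as the last MOM group is gone
Reagents that add atoms: none
Why: Acid-catalysed acetal methanolysis should remove the three MOM ethers (the 5-O-MOM group fastest, assisted by the peri carbonyl), and at this mild temperature the prenyl groups should not cyclise onto the phenols and C2 should keep its configuration.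

Compound list
1 | 2,4,6-trihydroxybenzaldehyde | O=Cc1c(O)cc(O)cc1O | starting material
2 | prenyl bromide (1-bromo-3-methylbut-2-ene) | CC(C)=CCBr | starting material
3 | 2,4,6-trihydroxy-3,5-bis(3-methylbut-2-en-1-yl)benzaldehyde | O=Cc1c(O)c(CC=C(C)C)c(O)c(CC=C(C)C)c1O | intermediate
4 | 2-hydroxy-4,6-bis(methoxymethoxy)-3,5-bis(3-methylbut-2-en-1-yl)benzaldehyde | O=Cc1c(O)c(CC=C(C)C)c(OCOC)c(CC=C(C)C)c1OCOC | intermediate
5 | 4-hydroxybenzaldehyde | O=Cc1ccc(O)cc1 | starting material
6 | 4-hydroxy-3-(3-methylbut-2-en-1-yl)benzaldehyde | O=Cc1ccc(O)c(CC=C(C)C)c1 | intermediate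
7 | 4-(methoxymethoxy)-3-(3-methylbut-2-en-1-yl)benzaldehyde | O=Cc1ccc(OCOC)c(CC=C(C)C)c1 | intermediate
8 | rac-2-chloro-1-[4-(methoxymethoxy)-3-(3-methylbut-2-en-1-yl)phenyl]ethanol | OC(CCl)c1ccc(OCOC)c(CC=C(C)C)c1 | intermediate
9 | rac-2-{2-chloro-1-[4-(methoxymethoxy)-3-(3-methylbut-2-en-1-yl)phenyl]ethoxy}-4,6-bis(methoxymethoxy)-3,5-bis(3-methylbut-2-en-1-yl)benzaldehyde | O=Cc1c(OC(CCl)c2ccc(OCOC)c(CC=C(C)C)c2)c(CC=C(C)C)c(OCOC)c(CC=C(C)C)c1OCOC | intermediate
10 | 2-({1-[4-(methoxymethoxy)-3-(3-methylbut-2-en-1-yl)phenyl]ethenyl}oxy)-4,6-bis(methoxymethoxy)-3,5-bis(3-methylbut-2-en-1-yl)benzaldehyde | O=Cc1c(OC(=C)c2ccc(OCOC)c(CC=C(C)C)c2)c(CC=C(C)C)c(OCOC)c(CC=C(C)C)c1OCOC | intermediate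
11 | (2S)-5,7-bis(methoxymethoxy)-2-[4-(methoxymethoxy)-3-(3-methylbut-2-en-1-yl)phenyl]-6,8-bis(3-methylbut-2-en-1-yl)chroman-4-one | CC(C)=CCc1cc([C@@H]2CC(=O)c3c(OCOC)c(CC=C(C)C)c(OCOC)c(CC=C(C)C)c3O2)ccc1OCOC | intermediate
12 | (2S)-5,7-dihydroxy-2-[4-hydroxy-3-(3-methylbut-2-en-1-yl)phenyl]-6,8-bis(3-methylbut-2-en-1-yl)chroman-4-one | CC(C)=CCc1cc([C@@H]2CC(=O)c3c(O)c(CC=C(C)C)c(O)c(CC=C(C)C)c3O2)ccc1O | target

Total step count: 9
Longest linear sequence: 7 steps (steps 3 to 9, from 5 to 12)

Steps most likely to fail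

1. Step 8 (key step).
 - What may go wrong: decarbonylation of the acyl rhodium hydride, exo insertion to the five-membered ketone, Lewis-acid Prins-type attack of the enol ether on the aldehyde, or weak enantioface discrimination.
 - Fallback: it keeps the same ring closure but sets the stereocentre beforehand and closes the ring by a known acyl-anion alkylation. It sets out from chlorohydrin 8 and phenol 4 and comes back at 11.
 - Dess–Martin oxidation of 8 (CH2Cl2) should give 2-chloro-1-[4-(methoxymethoxy)-3-(3-methylbut-2-en-1-yl)phenyl]ethanone F1.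
 - Asymmetric transfer hydrogenation with RuCl[(R,R)-TsDPEN](p-cymene) in HCO2H/Et3N, which leaves the prenyl group alone, should give (S)-2-chloro-1-[4-(methoxymethoxy)-3-(3-methylbut-2-en-1-yl)phenyl]ethanol F2.
 - Mitsunobu coupling of F2 with 4 (PPh3, DIAD, toluene, low temperature to favour inversion) should give (R)-2-{2-chloro-1-[4-(methoxymethoxy)-3-(3-methylbut-2-en-1-yl)phenyl]ethoxy}-4,6-bis(methoxymethoxy)-3,5-bis(3-methylbut-2-en-1-yl)benzaldehyde F3.
 - N-heterocyclic carbene catalysis (3-benzyl-5-(2-hydroxyethyl)-4-methylthiazolium chloride, DBU, 1,4-dioxane, heat) then turns the aldehyde into its Breslow intermediate, which displaces the primary chloride in a 6-exo-tet SN2 closure. This is a known way to chroman-4-ones from 2-(2-haloethoxy)- or 2-(2-sulfonyloxyethoxy)benzaldehydes. It forms the C3–C4 bond without touching the stereocentre and gives 11; the base is kept to the minimum to protect the C2 configuration.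

2. Step 6.
 - What may go wrong: slow attack of the hindered, hydrogen-bonded phenol, with the activated benzylic alcohol lost by elimination or chloride capture.
 - Fallback: it replaces the Mitsunobu reaction by an epoxide opening. It sets out from aldehyde 7 and phenol 4 and comes back at 10.
 - Corey–Chaykovsky methylenation of 7 (Me3SI, NaH, DMSO/THF) should give 2-[4-(methoxymethoxy)-3-(3-methylbut-2-en-1-yl)phenyl]oxirane F4.
 - Opening of this electron-rich styrene oxide by 4 at the benzylic carbon (cat. Sc(OTf)3, CH2Cl2, −20 °C) should give 2-{2-hydroxy-1-[4-(methoxymethoxy)-3-(3-methylbut-2-en-1-yl)phenyl]ethoxy}-4,6-bis(methoxymethoxy)-3,5-bis(3-methylbut-2-en-1-yl)benzaldehyde F5.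
 - MsCl/Et3N converts F5 into 2-{2-(methanesulfonyloxy)-1-[4-(methoxymethoxy)-3-(3-methylbut-2-en-1-yl)phenyl]ethoxy}-4,6-bis(methoxymethoxy)-3,5-bis(3-methylbut-2-en-1-yl)benzaldehyde F6.
 - KOtBu in THF eliminates methanesulfonate from F6 to give enol ether 10.

3. Step 1.
 - What may go wrong: competition of O-alkylation, mono-alkylation and geminal over-alkylation with dearomatisation of ring A.
 - Fallback: it replaces phenoxide alkylation by halogenation and cross-coupling. It sets out from 1 and comes back at 4.
 - Double iodination of 1 (N-iodosuccinimide, 2 equiv, MeCN, 0 °C) should give 2,4,6-trihydroxy-3,5-diiodobenzaldehyde F7.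
 - MOMCl/iPr2NEt as in step 2 should give 2-hydroxy-3,5-diiodo-4,6-bis(methoxymethoxy)benzaldehyde F8.
 - Double Stille coupling of F8 with tributyl(3-methylbut-2-en-1-yl)stannane (Pd(PPh3)4, a complex of zerovalent palladium, DMF, 90 °C) should install both prenyl groups with the linear regiochemistry and give 4.

Further compounds
F1 | step 8 | 2-chloro-1-[4-(methoxymethoxy)-3-(3-methylbut-2-en-1-yl)phenyl]ethanone | O=C(CCl)c1ccc(OCOC)c(CC=C(C)C)c1
F2 | step 8 | (S)-2-chloro-1-[4-(methoxymethoxy)-3-(3-methylbut-2-en-1-yl)phenyl]ethanol | ClC[C@@H](O)c1ccc(OCOC)c(CC=C(C)C)c1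
F3 | step 8 | (R)-2-{2-chloro-1-[4-(methoxymethoxy)-3-(3-methylbut-2-en-1-yl)phenyl]ethoxy}-4,6-bis(methoxymethoxy)-3,5-bis(3-methylbut-2-en-1-yl)benzaldehyde | ClC[C@H](Oc1c(C=O)c(OCOC)c(CC=C(C)C)c(OCOC)c1CC=C(C)C)c1ccc(OCOC)c(CC=C(C)C)c1
F4 | step 6 | 2-[4-(methoxymethoxy)-3-(3-methylbut-2-en-1-yl)phenyl]oxirane | C1OC1c1ccc(OCOC)c(CC=C(C)C)c1
F5 | step 6 | 2-{2-hydroxy-1-[4-(methoxymethoxy)-3-(3-methylbut-2-en-1-yl)phenyl]ethoxy}-4,6-bis(methoxymethoxy)-3,5-bis(3-methylbut-2-en-1-yl)benzaldehyde | O=Cc1c(OC(CO)c2ccc(OCOC)c(CC=C(C)C)c2)c(CC=C(C)C)c(OCOC)c(CC=C(C)C)c1OCOC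
F6 | step 6 | 2-{2-(methanesulfonyloxy)-1-[4-(methoxymethoxy)-3-(3-methylbut-2-en-1-yl)phenyl]ethoxy}-4,6-bis(methoxymethoxy)-3,5-bis(3-methylbut-2-en-1-yl)benzaldehyde | O=Cc1c(OC(COS(C)(=O)=O)c2ccc(OCOC)c(CC=C(C)C)c2)c(CC=C(C)C)c(OCOC)c(CC=C(C)C)c1OCOC
F7 | step 1 | 2,4,6-trihydroxy-3,5-diiodobenzaldehyde | O=Cc1c(O)c(I)c(O)c(I)c1O
F8 | step 1 | 2-hydroxy-3,5-diiodo-4,6-bis(methoxymethoxy)benzaldehyde | O=Cc1c(O)c(I)c(OCOC)c(I)c1OCOC
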